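The enone C1(=O)–C2H=C3 with oxygen on C3, together with the syn C5/C6 diol, marks the ten-membered carbocycle as a masked cyclodeca-2,5-dienone. Joining C1 to C6 across that ring turns it into a cyclohexane (C1, C10, C9, C8, C7, C6), and everything rests on this reconnection. In the forward sense an anionic oxy-Cope rearrangement breaks C1–C6 and forms C3–C4 in one operation, enlarging the six-membered ring to the ten-membered one while setting C4 and the trans C5=C6 alkene. The precursor is a chair 1-(ethoxyethynyl)-2-[(E)-propenyl]cyclohexanol from (S)-carvone, bearing C7, C8 and C10, with the alkynyl and propenyl groups trans-diequatorial.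

Key step: step 13

Remarks on the chemistry (one line each):
- Target numbering is used throughout: C1 furanone carbonyl, C2 its CH, C3 the ring carbon bonded to the furanone oxygen, C4 (methyl), C5 (free hydroxyl), C6 (isobutyrate), C7 (bears C11, with C13 the methylene and C12 the lactone carbonyl), C8 (lactone oxygen), C9 (CH2), C10 (methyl and furanone oxygen).
- (S)-Carvone is the enantiomer needed: the C8 oxygen is introduced next to the carvone carbonyl and the carbonyl is then transposed, so the carvone carbonyl carbon ends as C9 and the stereocentre arrives as C7 with the configuration of the target.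
- The acetylide is added while C9–C10 is still an oxirane, because on a C10-alkoxy ketone it would enter anti to the axial C10 methyl and give the axial-alkynyl (cis) carbinol, from which only a cis C5=C6 alkene and the wrong C4 could arise.
- Compound 20 is drawn with C1 and C4 cis on C2=C3 (protonation of the cyclic allenolate from outside the ring, the usual geometry of a vinylogous ester); the other geometry would serve equally, since step 14 rebuilds this double bond inside the furanone.

Step 1
Reactants: 1 (S)-carvone
Product: 2 (5S)-5-(3-chloroprop-1-en-2-yl)-2-methylcyclohex-2-en-1-one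
Conditions: Ca(OCl)2, CO2 (solid), CH2Cl2/H2O, 0 °C
Reagents that add atoms: calcium hypochlorite, [Ca+2].[O-]Cl.[O-]Cl
Why: Hypochlorous acid generated in the flask should chlorinate the electron-rich 1,1-disubstituted alkene by an ene-type allylic chlorination with shift of the double bond, while the electron-poor enone alkene and the stereocentre (the future C7) stay untouched.

Step 2
Reactants: 2 (5S)-5-(3-chloroprop-1-en-2-yl)-2-methylcyclohex-2-en-1-one
Product: 3 (5R,6R)-5-(3-chloroprop-1-en-2-yl)-6-hydroxy-2-methylcyclohex-2-en-1-one
Conditions: NaN(SiMe3)2, THF, −78 °C; 2-(phenylsulfonyl)-3-phenyloxaziridine, −78 °C; AcOH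
Reagents that add atoms: 2-(phenylsulfonyl)-3-phenyloxaziridine, O=S(=O)(N1OC1c1ccccc1)c1ccccc1
Why: Kinetic deprotonation at the α′-methylene (the future C8) and oxidation of the sodium enolate by the N-sulfonyloxaziridine should place the hydroxyl on the face opposite the neighbouring side chain (enolate hydroxylation), which sets C8 trans to C7.

Step 3
Reactants: 3 (5R,6R)-5-(3-chloroprop-1-en-2-yl)-6-hydroxy-2-methylcyclohex-2-en-1-one
Product: 5 (5R,6R)-6-hydroxy-5-(3-hydroxyprop-1-en-2-yl)-2-methylcyclohex-2-en-1-one, via allylic acetate 4 (not isolated)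
Conditions: KOAc, Bu4NI (cat.), DMF, 50 °C; then K2CO3 (cat.), MeOH, 0 °C
Reagents that add atoms: potassium acetate, CC(=O)[O-].[K+]
Why: Acetate should displace the primary allylic chloride in an SN2 reaction and base-catalysed transesterification with methanol then frees the primary alcohol, neither operation touching the two stereocentres.

Step 4
Reactants: 5 (5R,6R)-6-hydroxy-5-(3-hydroxyprop-1-en-2-yl)-2-methylcyclohex-2-en-1-one
Product: 6 (5R,6R)-6-(tert-butyldimethylsilyloxy)-5-[3-(tert-butyldimethylsilyloxy)prop-1-en-2-yl]-2-methylcyclohex-2-en-1-one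
Conditions: TBSCl (2.5 equiv), imidazole, DMF, rt
Reagents that add atoms: tert-butyldimethylsilyl chloride, CC(C)(C)[Si](C)(C)Cl
Why: Silylation with the silyl chloride and imidazole should convert both hydroxyl groups into tert-butyldimethylsilyl ethers, which withstand the basic, nucleophilic and hydride reagents used up to the ring expansion.

Step 5
Reactants: 6 bis-silyl enone
Product: 7 epoxy ketone (oxirane across the former enone double bond; oxirane oxygen trans to the side chain)
Conditions: 30% H2O2, NaOH (cat.), MeOH, 0 °C
Reagents that add atoms: hydrogen peroxide, OO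
Why: In this Weitz–Scheffer epoxidation hydroperoxide anion should add to the enone β-carbon (the future C1) from the face opposite the C7 side chain, as it does with carvone itself, so that the oxirane oxygen ends trans to that side chain.

Step 6
Reactants: 7 epoxy ketone
Product: 9 allylic alcohol (C1 hydroxyl and C8 silyloxy both trans to the C7 side chain; C9=C10 alkene), via epoxy hydrazone 8 (not isolated)
Conditions: N2H4·H2O, AcOH (cat.), MeOH, 0 °C to rt
Reagents that add atoms: none
Why: In the Wharton transposition the hydrazone 8 should open the oxirane to an alkenyl diazene that loses dinitrogen, which moves the double bond to C9=C10 and leaves the hydroxyl on C1 with its C–O bond intact and therefore trans to the C7 side chain.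

Step 7
Reactants: 9 allylic alcohol
Product: 10 epoxy alcohol (C9–C10 oxirane on the face of the C1 hydroxyl)
Conditions: VO(acac)2 (cat.), t-BuOOH, CH2Cl2, 0 °C to rt
Reagents that add atoms: tert-butyl hydroperoxide, CC(C)(C)OO
Why: Vanadium-catalysed hydroxyl-directed epoxidation should deliver oxygen to C9=C10 on the face of the pseudoaxial C1 hydroxyl, which puts the C10 oxygen trans to the C7 side chain and cis to the C8 silyloxy group as in the target, and it should not touch the isolated 1,1-disubstituted alkene.

Step 8
Reactants: 10 epoxy alcohol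
Product: 11 C1 ketone with the C9–C10 oxirane
Conditions: nPr4N[RuO4] (cat.), N-methylmorpholine N-oxide, 4 Å molecular sieves, CH2Cl2, rt
Reagents that add atoms: none
Why: The Ley–Griffith oxidation should turn the secondary alcohol into the ketone under neutral conditions that spare the oxirane and both silyl ethers.

Step 9
Reactants: 11 C1 ketone with the C9–C10 oxirane; 12 (E)-1-bromoprop-1-ene
Product: 13 C6-[(E)-prop-1-enyl] epoxy ketone (propenyl trans to the C7 side chain)
Conditions: LiN(SiMe3)2, Pd(OAc)2 (cat.), P(t-Bu)3 (cat.), toluene/THF, rt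
Reagents that add atoms: none
Why: Palladium-catalysed α-alkenylation of the lithium enolate, which can form only at C6, should proceed by oxidative addition of the alkenyl bromide and reductive elimination with retention of the (E) geometry, and the enolisable C6 centre should settle with the propenyl group equatorial and trans to the C7 side chain.

Step 10
Reactants: 13 C6-[(E)-prop-1-enyl] epoxy ketone; 14 ethoxyacetylene
Product: 15 1-(ethoxyethynyl) epoxy carbinol (alkynyl anti to the oxirane oxygen and trans to the propenyl group)
Conditions: 14, n-BuLi, THF, −78 °C; LaCl3·2LiCl (cat.); then 13, −78 °C; H2O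
Reagents that add atoms: none
Why: The lithium acetylide should add to the ketone from the face opposite the oxirane oxygen on C10 (1,2-addition, with the lanthanum salt suppressing enolisation), which places the alkynyl group cis to the C10 methyl and trans to the C6 propenyl group, the arrangement that the ring expansion requires.

Step 11
Reactants: 15 1-(ethoxyethynyl) epoxy carbinol
Product: 16 C1,C10-diol (C9 now CH2)
Conditions: LiEt3BH, THF, 0 °C to rt; H2O
Reagents that add atoms: none
Why: The borohydride should open the trisubstituted oxirane by SN2 attack at the secondary carbon C9, because the fully substituted C10 next to the quaternary C1 is shielded, so that C10 keeps its oxygen and configuration as a tertiary alcohol while the ynol ether is left alone.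

Step 12
Reactants: 16 C1,C10-diol
Product: 17 (1R,2R,4S,5R,6S)-4-(tert-butyldimethylsilyloxy)-5-[3-(tert-butyldimethylsilyloxy)prop-1-en-2-yl]-1-(ethoxyethynyl)-2-(methoxymethoxy)-2-methyl-6-[(E)-prop-1-enyl]cyclohexan-1-ol
Conditions: MeOCH2Cl, iPr2NEt, Bu4NI (cat.), CH2Cl2, 0 to 40 °C
Reagents that add atoms: chloromethyl methyl ether, COCCl
Why: Alkylation with chloromethyl methyl ether and a hindered amine should occur at the equatorial C10 hydroxyl in preference to the axial and propargylic C1 hydroxyl (steric differentiation of two tertiary alcohols), giving an acetal that can neither migrate to the C1 alkoxide nor add to the ynol ether in the next step.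

Step 13
Reactants: 17 1-(ethoxyethynyl)-2-[(E)-propenyl]cyclohexanol precursor
Product: 20 (4S,7R,8S,10R)-3-ethoxycyclodeca-2,5-dienone with trans C5=C6 (C10 methoxymethyl ether and both silyl ethers retained), via potassium alkoxide 18 (not isolated), via potassium allenolate 19 (not isolated)
Conditions: KH, 18-crown-6, THF, 0 °C to rt; AcOH, −78 °C
Reagents that add atoms: none
Why: Proposed new method: in alkoxide 18, axial on a chair that holds the ethoxyethynyl and propenyl groups trans-diequatorial, the oxygen lone pairs labilise the adjacent C1–C6 bond, and a concerted [3,3]-sigmatropic shift should follow in which C3 of the ynol ether bonds to C4 as C1–C6 breaks, giving the cyclic allenolate 19, which is protonated at C2 from outside the ring. The closest known reaction type is the anionic oxy-Cope ring expansion of 1-alkynyl-2-alkenylcyclohexanols to cyclodecadienones; what is new is the alkoxy-substituted alkyne, whose oxygen makes the reacting π bond more electron-rich but should not change the course of the reaction. No chain ends are joined: the ten-membered ring is obtained because four atoms (C2, C3, C4, C5) come to lie between C1 and C6 of the cyclohexane when the six-centre pericyclic array collapses. The configuration of C6 is relayed to C4: with the C6 hydrogen lying in the plane of the propenyl group (minimal allylic strain) C3 must reach C4 on the side from which C1 departs, so the (E)-propenyl group leads to (4S) and to a trans C5=C6 bond. The step needs the sigmatropic shift to outrun loss of ethoxyacetylide, silyl transfer and attack of oxygen on the ynol ether, which the crown-ether-separated alkoxide, the non-migrating acetal on the C10 oxygen and the equatorial placement of both π partners should secure.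

Step 14
Reactants: 20 3-ethoxycyclodeca-2,5-dienone
Product: 21 furanone diol (C3–O–C10 bridge; free C8 and C12 hydroxyls; trans C5=C6)
Conditions: HCl (aq), MeOH/THF, 0 to 40 °C
Reagents that add atoms: none
Why: Acid should remove the methoxymethyl and silyl groups and let the freed C10 hydroxyl attack C3 of the protonated vinylogous ester in a 5-exo closure with loss of ethanol, the established acid cyclisation of α′-hydroxy β-alkoxy enones to 3(2H)-furanones, which also rebuilds the C2=C3 double bond inside the five-membered ring.

Step 15
Reactants: 21 furanone diol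
Product: 24 α-methylene γ-lactone (C12 carbonyl bonded to the C8 oxygen), via hydroxy enal 22 (not isolated), via lactol 23 (not isolated)
Conditions: MnO2 (excess), CH2Cl2, rt
Reagents that add atoms: none
Why: Manganese dioxide should oxidise the allylic primary alcohol to the enal 22, whose lactol 23 with the C8 hydroxyl is oxidised in turn to the α-methylene γ-lactone (oxidative lactonisation of a 2-methylene-1,4-diol), the non-allylic C8 alcohol itself being inert to the reagent.

Step 16
Reactants: 24 α-methylene γ-lactone
Product: 25 (5S,6S)-diol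
Conditions: OsO4 (cat.), (DHQ)2PHAL (cat.), N-methylmorpholine N-oxide, acetone/H2O, 0 °C
Reagents that add atoms: N-methylmorpholine N-oxide, C[N+]1([O-])CCOCC1; water, O
Why: Osmium tetroxide under Upjohn conditions should dihydroxylate the strained, electron-rich trans C5=C6 alkene in preference to the two conjugated alkenes and add both oxygens syn from the outer face, the inner face being covered by the transannular furanone, which gives (5S,6S), and the (DHQ)2PHAL ligand favours the same face of a trans-disubstituted alkene.

Step 17
Reactants: 25 (5S,6S)-diol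
Product: 27 target CNP0141385.1 (C6 isobutyrate with free C5 hydroxyl), via cyclic orthoester 26 (not isolated)
Conditions: Me2CHC(OMe)3, PPTS (cat.), CH2Cl2, rt; then AcOH/H2O, 0 °C to rt
Reagents that add atoms: trimethyl orthoisobutyrate, COC(OC)(OC)C(C)C; water, O
Why: Acid-catalysed exchange should tie the diol up as the cyclic orthoester 26, and mild aqueous acid should open it through the dioxolanylium ion and its hemiorthoester with release of the less hindered C5 oxygen, so that the acyl group stays on the more hindered C6 oxygen beside the lactone (regioselective monoacylation by orthoester hydrolysis) under conditions that allow neither acyl migration nor conjugate addition.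

Compound list

1 | (S)-carvone, (5S)-2-methyl-5-(prop-1-en-2-yl)cyclohex-2-en-1-one | CC1=CC[C@@H](CC1=O)C(C)=C | starting material
2 | (5S)-5-(3-chloroprop-1-en-2-yl)-2-methylcyclohex-2-en-1-one | O=C1C[C@@H](C(=C)CCl)CC=C1C | intermediate
3 | (5R,6R)-5-(3-chloroprop-1-en-2-yl)-6-hydroxy-2-methylcyclohex-2-en-1-one (hydroxyl trans to the side chain) | O=C1[C@H](O)[C@@H](C(=C)CCl)CC=C1C | intermediate
4 | allylic acetate of 3, (5R,6R)-5-(3-acetoxyprop-1-en-2-yl)-6-hydroxy-2-methylcyclohex-2-en-1-one (not isolated) | O=C1[C@H](O)[C@@H](C(=C)COC(C)=O)CC=C1C | intermediate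
5 | (5R,6R)-6-hydroxy-5-(3-hydroxyprop-1-en-2-yl)-2-methylcyclohex-2-en-1-one | O=C1[C@H](O)[C@@H](C(=C)CO)CC=C1C | intermediate
6 | (5R,6R)-6-(tert-butyldimethylsilyloxy)-5-[3-(tert-butyldimethylsilyloxy)prop-1-en-2-yl]-2-methylcyclohex-2-en-1-one | O=C1[C@H](O[Si](C)(C)C(C)(C)C)[C@@H](C(=C)CO[Si](C)(C)C(C)(C)C)CC=C1C | intermediate
7 | 2,3-epoxide of 6, oxirane oxygen trans to the side chain | O=C1[C@H](O[Si](C)(C)C(C)(C)C)[C@@H](C(=C)CO[Si](C)(C)C(C)(C)C)C[C@@H]2O[C@]12C | intermediate
8 | hydrazone of 7 (not isolated) | NN=C1[C@H](O[Si](C)(C)C(C)(C)C)[C@@H](C(=C)CO[Si](C)(C)C(C)(C)C)C[C@@H]2O[C@]12C | intermediate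
9 | 4-(tert-butyldimethylsilyloxy)-5-[3-(tert-butyldimethylsilyloxy)prop-1-en-2-yl]-2-methylcyclohex-2-en-1-ol, 1-OH and 4-OSi both trans to the 5-side chain | O[C@@H]1C(C)=C[C@H](O[Si](C)(C)C(C)(C)C)[C@@H](C(=C)CO[Si](C)(C)C(C)(C)C)C1 | intermediate
10 | 2,3-epoxide of 9 on the face of the hydroxyl | O[C@@H]1[C@]2(C)O[C@@H]2[C@H](O[Si](C)(C)C(C)(C)C)[C@@H](C(=C)CO[Si](C)(C)C(C)(C)C)C1 | intermediate
11 | epoxy ketone from 10 (C1 ketone, C9–C10 oxirane) | O=C1[C@]2(C)O[C@@H]2[C@H](O[Si](C)(C)C(C)(C)C)[C@@H](C(=C)CO[Si](C)(C)C(C)(C)C)C1 | intermediate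
12 | (E)-1-bromoprop-1-ene | C/C=C/Br | starting material
13 | C6-[(E)-prop-1-enyl] derivative of 11, propenyl trans to the C7 side chain | O=C1[C@]2(C)O[C@@H]2[C@H](O[Si](C)(C)C(C)(C)C)[C@@H](C(=C)CO[Si](C)(C)C(C)(C)C)[C@@H]1/C=C/C | intermediate
14 | ethoxyacetylene | CCOC#C | starting material
15 | 1-(ethoxyethynyl) carbinol of 13, alkynyl anti to the oxirane oxygen and trans to the propenyl group | CCOC#C[C@@]1(O)[C@]2(C)O[C@@H]2[C@H](O[Si](C)(C)C(C)(C)C)[C@@H](C(=C)CO[Si](C)(C)C(C)(C)C)[C@@H]1/C=C/C | intermediate
16 | C1,C10-diol: 1-(ethoxyethynyl)-2-methyl-6-[(E)-propenyl]cyclohexane-1,2-diol with the C8 silyloxy group and the C7 silyloxymethylvinyl group | CCOC#C[C@@]1(O)[C@](C)(O)C[C@H](O[Si](C)(C)C(C)(C)C)[C@@H](C(=C)CO[Si](C)(C)C(C)(C)C)[C@@H]1/C=C/C | intermediate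
17 | (1R,2R,4S,5R,6S)-4-(tert-butyldimethylsilyloxy)-5-[3-(tert-butyldimethylsilyloxy)prop-1-en-2-yl]-1-(ethoxyethynyl)-2-(methoxymethoxy)-2-methyl-6-[(E)-prop-1-enyl]cyclohexan-1-ol (oxy-Cope precursor) | CCOC#C[C@@]1(O)[C@](C)(OCOC)C[C@H](O[Si](C)(C)C(C)(C)C)[C@@H](C(=C)CO[Si](C)(C)C(C)(C)C)[C@@H]1/C=C/C | intermediate
18 | potassium alkoxide of 17 (not isolated) | CCOC#C[C@@]1([O-])[C@](C)(OCOC)C[C@H](O[Si](C)(C)C(C)(C)C)[C@@H](C(=C)CO[Si](C)(C)C(C)(C)C)[C@@H]1/C=C/C.[K+] | intermediate
19 | potassium allenolate, ten-membered 3-ethoxy-1-oxido-1,2-diene with trans C5=C6 (not isolated) | [K+].[O-]C1=C=C(OCC)[C@@H](C)/C=C/[C@H](C(=C)CO[Si](C)(C)C(C)(C)C)[C@@H](O[Si](C)(C)C(C)(C)C)C[C@@]1(C)OCOC | intermediate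
20 | (2E,4S,5E,7R,8S,10R)-3-ethoxy-4,10-dimethyl-10-(methoxymethoxy)-8-(tert-butyldimethylsilyloxy)-7-[3-(tert-butyldimethylsilyloxy)prop-1-en-2-yl]cyclodeca-2,5-dien-1-one | O=C1/C=C(OCC)\[C@@H](C)/C=C/[C@H](C(=C)CO[Si](C)(C)C(C)(C)C)[C@@H](O[Si](C)(C)C(C)(C)C)C[C@@]1(C)OCOC | intermediate
21 | furanone diol: C3–O–C10 bridged 3(2H)-furanone with free C8 and C12 hydroxyls and trans C5=C6 | O=C1C=C2[C@@H](C)/C=C/[C@H](C(=C)CO)[C@@H](O)C[C@@]1(C)O2 | intermediate
22 | hydroxy enal (C12 aldehyde, free C8 hydroxyl; not isolated) | O=C1C=C2[C@@H](C)/C=C/[C@H](C(=C)C=O)[C@@H](O)C[C@@]1(C)O2 | intermediate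
23 | lactol (C12 hemiacetal with the C8 oxygen; not isolated) | O=C1C=C2[C@@H](C)/C=C/[C@@H]3C(=C)C(O)O[C@H]3C[C@@]1(C)O2 | intermediate
24 | α-methylene γ-lactone with furanone and trans C5=C6 | O=C1C=C2[C@@H](C)/C=C/[C@@H]3C(=C)C(=O)O[C@H]3C[C@@]1(C)O2 | intermediate
25 | (5S,6S)-diol | O=C1C=C2[C@@H](C)[C@H](O)[C@@H](O)[C@@H]3C(=C)C(=O)O[C@H]3C[C@@]1(C)O2 | intermediate
26 | cyclic methyl orthoisobutyrate of the C5/C6 diol (not isolated) | O=C1C=C2[C@@H](C)[C@@H]4OC(OC)(C(C)C)O[C@H]4[C@@H]3C(=C)C(=O)O[C@H]3C[C@@]1(C)O2 | intermediate
27 | CNP0141385.1, (4S,5S,6S,7R,8S,10R) furanone lactone with C5 hydroxyl and C6 isobutyrate | C=C1C(=O)O[C@H]2C[C@@]3(C)OC(=CC3=O)[C@@H](C)[C@H](O)[C@@H](OC(=O)C(C)C)[C@H]12 | target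

Total step count: 17.
Longest linear sequence: 17 steps, from (S)-carvone 1 to 27; 12 and 14 are bought and enter in steps 9 and 10.

Steps most likely to fail

1. Step 13 (ring expansion). What may go wrong: fragmentation of the alkoxide by loss of potassium ethoxyacetylide, or a sigmatropic shift too slow to compete with silyl transfer. The fallback uses known chemistry: the C3–C4 bond is made by the anionic oxy-Cope rearrangement of a 1,2-dialkenylcyclohexanol and the C2=C3 double bond is added afterwards. Setting out from 13, (Z)-2-ethoxyvinyllithium (from (Z)-1-bromo-2-ethoxyethene and t-BuLi, THF, −78 °C) should add anti to the oxirane oxygen to give the (Z)-2-ethoxyvinyl carbinol F1. LiEt3BH should open the oxirane to the diol F2, and chloromethyl methyl ether with iPr2NEt should give the C10 methoxymethyl ether F3. KH and 18-crown-6 in THF should rearrange F3 through the chair transition state, and protonation should give the 3-ethoxycyclodec-5-enone F4 with the trans C5=C6 bond and (4S). Dehydrogenation of F4 at its only enolisable position (LiN(SiMe3)2, then N-tert-butylbenzenesulfinimidoyl chloride, THF, −78 °C) should introduce the C2=C3 double bond and so return to the route at 20.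

2. Step 9 (propenylation). What may go wrong: base-induced opening or ring contraction of the epoxy ketone at the temperature of the coupling, or migration of the new double bond into conjugation with the ketone. Setting out from 11, the lithium enolate (LiN(iPr)2, THF, −78 °C) is alkylated with allyl bromide at low temperature to give the allyl ketone F5, with the allyl group trans to the C7 side chain. One-position isomerisation of the terminal alkene with a palladium hydride catalyst (Pd(dba)2, P(t-Bu)3, isobutyryl chloride, toluene, rt) should then give the (E)-propenyl ketone, returning at 13.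

3. Step 17 (monoacylation). What may go wrong: collapse of the hemiorthoester toward the C5 ester, which would happen if C5 and not C6 carried the more hindered oxygen. The fallback uses the opposite selection principle. Setting out from 25, direct acylation under steric control (isobutyryl chloride, 2,4,6-collidine, CH2Cl2, −20 °C, without a nucleophilic amine so that the methylene lactone is spared) should acylate the less hindered hydroxyl and lead straight to 27; no new compound is formed (F0).

Further compounds

F1 | step 13 | (Z)-2-ethoxyvinyl carbinol from 13 (vinyl group anti to the oxirane oxygen) | CCO/C=C\[C@@]1(O)[C@]2(C)O[C@@H]2[C@H](O[Si](C)(C)C(C)(C)C)[C@@H](C(=C)CO[Si](C)(C)C(C)(C)C)[C@@H]1/C=C/C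
F2 | step 13 | C1,C10-diol of the (Z)-2-ethoxyvinyl series | CCO/C=C\[C@@]1(O)[C@](C)(O)C[C@H](O[Si](C)(C)C(C)(C)C)[C@@H](C(=C)CO[Si](C)(C)C(C)(C)C)[C@@H]1/C=C/C
F3 | step 13 | C10 methoxymethyl ether of F2 (1,2-dialkenylcyclohexanol) | CCO/C=C\[C@@]1(O)[C@](C)(OCOC)C[C@H](O[Si](C)(C)C(C)(C)C)[C@@H](C(=C)CO[Si](C)(C)C(C)(C)C)[C@@H]1/C=C/C
F4 | step 13 | (3R,4S,7R,8S,10R)-3-ethoxycyclodec-5-enone with trans C5=C6 (C3 as expected from the chair transition state) | O=C1C[C@@H](OCC)[C@@H](C)/C=C/[C@H](C(=C)CO[Si](C)(C)C(C)(C)C)[C@@H](O[Si](C)(C)C(C)(C)C)C[C@@]1(C)OCOC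
F5 | step 9 | C6-allyl epoxy ketone from 11 (allyl trans to the C7 side chain) | O=C1[C@]2(C)O[C@@H]2[C@H](O[Si](C)(C)C(C)(C)C)[C@@H](C(=C)CO[Si](C)(C)C(C)(C)C)[C@@H]1CC=C
F0 | step 17 | none | none
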